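**Retrosynthetic overview**
1. Planaic acid 13 comes from depside aldehyde 12 by a final aldehyde-to-acid oxidation; the carboxyl of ring A (the benzoic acid ring) is carried at the aldehyde level.
2. 12 is cut at the bond between the ester carbonyl carbon and C-1 of ring B (the 2,4-dimethoxy-6-pentylphenyl ring), giving aryl formate 7 and aryl iodide 9. Both carbons are electrophilic; Pd and base turn the formate into an aryloxycarbonyl anion equivalent (CO-free aryloxycarbonylation).
3. Enabling feature: C-1 of ring B is para to one OMe and ortho to the other, so it is the most nucleophilic CH of olivetol dimethyl ether and takes iodine directly. The ester oxygen is para to the carbonyl carbon of ring A, so this phenoxide leaves and re-enters easily and its formate releases CO under NEt3.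
4. 7 comes from olivetol by formylation, 4-O-MOM protection, 2-O-methylation, MOM removal and O-formylation; 9 comes from olivetol dimethyl ether by iodination.
5. No ring is formed: both benzene rings are bought intact.

Key step: step 7

Remark: the target has no stereocentre and is achiral, so there is no enantiomer to select and no step sets configuration. Olivetol and olivetol dimethyl ether are taken as commercial.

**Step 1**
Reactants: 1 olivetol (5-pentylbenzene-1,3-diol)
Product: 3 2,4-dihydroxy-6-pentylbenzaldehyde, via iminium chloride 2 (not isolated)
Conditions: POCl3, DMF, 0 °C to rt; then H2O, 50 °C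
Reagents that add atoms: N,N-dimethylformamide, CN(C)C=O; water, O
Why: Vilsmeier–Haack formylation, in which the chloroiminium ion should attack the ring carbon para to one OH and ortho to the other (the carbon between the two OH groups is shielded on both sides), and the iminium salt is hydrolysed on work-up.

**Step 2**
Reactants: 3 2,4-dihydroxy-6-pentylbenzaldehyde
Product: 4 2-hydroxy-4-(methoxymethoxy)-6-pentylbenzaldehyde
Conditions: MOMCl (1.05 equiv), i-Pr2NEt, CH2Cl2, 0 °C
Reagents that add atoms: chloromethyl methyl ether, COCCl
Why: Williamson-type O-alkylation (MOM protection), which should take only the 4-OH because it is the more acidic and is free, while the 2-OH is held in a hydrogen bond to the aldehyde.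

**Step 3**
Reactants: 4 2-hydroxy-4-(methoxymethoxy)-6-pentylbenzaldehyde
Product: 5 2-methoxy-4-(methoxymethoxy)-6-pentylbenzaldehyde
Conditions: MeI, K2CO3, DMF, 40 °C
Reagents that add atoms: iodomethane, CI
Why: Williamson ether synthesis, in which carbonate in DMF deprotonates the chelated 2-OH for methylation while the MOM acetal and the non-enolisable aldehyde are inert.

**Step 4**
Reactants: 5 2-methoxy-4-(methoxymethoxy)-6-pentylbenzaldehyde
Product: 6 4-hydroxy-2-methoxy-6-pentylbenzaldehyde
Conditions: conc. HCl (cat.), MeOH, 50 °C; aqueous work-up
Reagents that add atoms: none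
Why: acid-catalysed acetal cleavage (MOM removal), which should free the phenol while the aryl methyl ether stays, and any dimethyl acetal of the aldehyde reverts on aqueous work-up.

**Step 5**
Reactants: 6 4-hydroxy-2-methoxy-6-pentylbenzaldehyde
Product: 7 4-formyl-3-methoxy-5-pentylphenyl formate
Conditions: HCO2H/Ac2O (premixed, 60 °C, gives AcOCHO), then 6, NaOAc, toluene, 0 °C to rt; non-aqueous work-up, used crude
Reagents that add atoms: acetic formic anhydride, CC(=O)OC=O
Why: O-formylation of a phenol by a mixed anhydride, in which the phenoxide should attack the more electrophilic and less hindered formyl carbonyl, so the formate and not the acetate is expected.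

**Step 6**
Reactants: 8 olivetol dimethyl ether (1,3-dimethoxy-5-pentylbenzene)
Product: 9 2-iodo-1,5-dimethoxy-3-pentylbenzene
Conditions: NIS (1.05 equiv), MeCN, 0 °C to rt
Reagents that add atoms: N-iodosuccinimide, O=C1CCC(=O)N1I
Why: electrophilic aromatic iodination (SEAr), which should go to the ring carbon para to one OMe and ortho to the other, next to the pentyl group, because the carbon between the two OMe groups is shielded on both sides, and one equivalent of NIS should keep it at the mono-iodide.

**Step 7**
Reactants: 7 4-formyl-3-methoxy-5-pentylphenyl formate (1.3 equiv); 9 2-iodo-1,5-dimethoxy-3-pentylbenzene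
Product: 12 4-formyl-3-methoxy-5-pentylphenyl 2,4-dimethoxy-6-pentylbenzoate, via triethylammonium aryloxide 10 (not isolated), via carbon monoxide 11 (not isolated)
Conditions: Pd(OAc)2 (5 mol %), Xantphos (10 mol %), NEt3 (2 equiv), toluene, 80 °C, sealed tube
Reagents that add atoms: none
Why: NEt3 splits formate 7 into triethylammonium aryloxide 10 and carbon monoxide 11, Pd(0)/Xantphos adds oxidatively to the C–I bond of 9, CO inserts to give an aroylpalladium(II) species in which the new aryl C–C(=O) bond is made, and aryloxide 10 then takes the acyl group from palladium to give ester 12 and Pd(0), so the formyl carbon of 7 ends up bonded to the former C–I carbon of 9. The closest known reaction type is the palladium-catalysed, CO-gas-free aryloxycarbonylation of aryl halides with aryl formates. No ring is closed and no stereocentre is formed. The step needs chemoselectivity for carbonylative C–C coupling over direct C–O coupling to a diaryl ether and over protodeiodination; CO insertion into this electron-rich aryl–Pd bond flanked by OMe and pentyl should be fast because it relieves steric strain, and the wide bite angle of Xantphos favours acyl–O bond formation. Site selectivity is fixed by the position of iodine, and the aldehyde of ring A should be inert to Pd(0)/NEt3 at 80 °C, so the two partners combine without protecting groups.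

**Step 8**
Reactants: 12 4-formyl-3-methoxy-5-pentylphenyl 2,4-dimethoxy-6-pentylbenzoate
Product: 13 planaic acid (4-[(2,4-dimethoxy-6-pentylbenzoyl)oxy]-2-methoxy-6-pentylbenzoic acid)
Conditions: NaClO2, NaH2PO4, 2-methyl-2-butene (excess), t-BuOH/THF/H2O, 0 °C to rt; acidify to pH 3
Reagents that add atoms: sodium chlorite, [Na+].[O-]Cl=O
Why: Pinnick (Lindgren) oxidation, in which chlorous acid adds to the aldehyde and fragments to the carboxylic acid and HOCl, which 2-methyl-2-butene should trap before it chlorinates the electron-rich rings, while the mildly acidic buffer should leave the aryl ester untouched.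

**Compound list**
1 | olivetol (5-pentylbenzene-1,3-diol) | CCCCCc1cc(O)cc(O)c1 | starting material
2 | N-[(2,4-dihydroxy-6-pentylphenyl)methylidene]-N-methylmethanaminium chloride | CCCCCc1cc(O)cc(O)c1C=[N+](C)C.[Cl-] | intermediate
3 | 2,4-dihydroxy-6-pentylbenzaldehyde | CCCCCc1cc(O)cc(O)c1C=O | intermediate
4 | 2-hydroxy-4-(methoxymethoxy)-6-pentylbenzaldehyde | CCCCCc1cc(OCOC)cc(O)c1C=O | intermediate
5 | 2-methoxy-4-(methoxymethoxy)-6-pentylbenzaldehyde | CCCCCc1cc(OCOC)cc(OC)c1C=O | intermediate
6 | 4-hydroxy-2-methoxy-6-pentylbenzaldehyde | CCCCCc1cc(O)cc(OC)c1C=O | intermediate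
7 | 4-formyl-3-methoxy-5-pentylphenyl formate | CCCCCc1cc(OC=O)cc(OC)c1C=O | intermediate
8 | olivetol dimethyl ether (1,3-dimethoxy-5-pentylbenzene) | CCCCCc1cc(OC)cc(OC)c1 | starting material
9 | 2-iodo-1,5-dimethoxy-3-pentylbenzene | CCCCCc1cc(OC)cc(OC)c1I | intermediate
10 | triethylammonium 4-formyl-3-methoxy-5-pentylphenoxide | CCCCCc1cc([O-])cc(OC)c1C=O.CC[NH+](CC)CC | intermediate
11 | carbon monoxide | [C-]#[O+] | intermediate
12 | 4-formyl-3-methoxy-5-pentylphenyl 2,4-dimethoxy-6-pentylbenzoate | CCCCCc1cc(OC(=O)c2c(CCCCC)cc(OC)cc2OC)cc(OC)c1C=O | intermediate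
13 | planaic acid | CCCCCc1cc(OC(=O)c2c(CCCCC)cc(OC)cc2OC)cc(OC)c1C(=O)O | target

**Total step count:** 8
**Longest linear sequence:** 7 steps (steps 1–5, 7, 8 from olivetol); step 6 is a one-step side branch.

**Three steps most likely to fail**

Step 7 (key step). The carbonylation at the doubly ortho-substituted aryl–palladium centre may be slow, so that carbon monoxide leaves the solution, the formate is used up unproductively and the iodide is reduced or left unchanged. Fallback: the route sets out from 9 and 6 and uses the classical depside esterification instead of the carbonylation. Iodine–lithium exchange on 9 (n-BuLi, THF, −78 °C) and a CO2 quench should give 2,4-dimethoxy-6-pentylbenzoic acid F1. F1 is then esterified with phenol 6 through its mixed trifluoroacetic anhydride (TFAA, toluene, rt). This comes back to the route at 12.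

Step 5. The formyl group may be lost by hydrolysis during isolation, or acetyl may be transferred in place of formyl. Fallback: the isolated formate is bypassed and the carbonyl carbon is supplied as CO gas. The route sets out from 6 and 9 and runs a three-component aryloxycarbonylation (Pd(OAc)2, Xantphos, CO 1 atm, NEt3, toluene, 80 °C), which comes back at 12; it makes no new compound F0.

Step 8. Hypochlorous acid that escapes the scavenger may chlorinate the electron-rich dimethoxyphenyl ring, or the activated aryl ester may be cleaved during oxidation and work-up. Fallback: the oxidation is moved ahead of the fragment union and the acid is carried as a benzyl ester, so the route ends in a hydrogenolysis. It sets out from 5, which is oxidised (NaClO2, NaH2PO4, 2-methyl-2-butene) to 2-methoxy-4-(methoxymethoxy)-6-pentylbenzoic acid F2. Benzylation (BnBr, K2CO3, DMF) gives benzyl 2-methoxy-4-(methoxymethoxy)-6-pentylbenzoate F3. HCl in MeOH frees benzyl 4-hydroxy-2-methoxy-6-pentylbenzoate F4, and acetic formic anhydride gives benzyl 4-(formyloxy)-2-methoxy-6-pentylbenzoate F5. The coupling of step 7 with 9 then gives benzyl 4-[(2,4-dimethoxy-6-pentylbenzoyl)oxy]-2-methoxy-6-pentylbenzoate F6, and hydrogenolysis (H2, Pd/C, EtOAc) comes back to the route at 13.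

**Further compounds**
F1 | step 7 | 2,4-dimethoxy-6-pentylbenzoic acid | CCCCCc1cc(OC)cc(OC)c1C(=O)O
F0 | step 5 | none | none
F2 | step 8 | 2-methoxy-4-(methoxymethoxy)-6-pentylbenzoic acid | CCCCCc1cc(OCOC)cc(OC)c1C(=O)O
F3 | step 8 | benzyl 2-methoxy-4-(methoxymethoxy)-6-pentylbenzoate | CCCCCc1cc(OCOC)cc(OC)c1C(=O)OCc1ccccc1
F4 | step 8 | benzyl 4-hydroxy-2-methoxy-6-pentylbenzoate | CCCCCc1cc(O)cc(OC)c1C(=O)OCc1ccccc1
F5 | step 8 | benzyl 4-(formyloxy)-2-methoxy-6-pentylbenzoate | CCCCCc1cc(OC=O)cc(OC)c1C(=O)OCc1ccccc1
F6 | step 8 | benzyl 4-[(2,4-dimethoxy-6-pentylbenzoyl)oxy]-2-methoxy-6-pentylbenzoate | CCCCCc1cc(OC(=O)c2c(CCCCC)cc(OC)cc2OC)cc(OC)c1C(=O)OCc1ccccc1
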